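**Plan**
1. Cuts: first the O–CH3 bond of a methyl helper on the phenol oxygen of the monobrominated ring (ring A). Then the bond between the CH2 carbon and C4 of ring A, which leaves 2,6-dibromo-4-methylphenol (1) and 2-bromoanisole (2), both commercial.
2. Enabling feature: in the dibrominated ring (ring B) the carbon bearing OH is para to the carbon bearing CH2, and both carbons ortho to the OH carry Br. A two-electron oxidation of ring B therefore has no nuclear outlet and is relayed to the exocyclic carbon as a p-quinone methide (ring C4=CH2).
3. Step 1: bromide-mediated anodic oxidation of 1 (ipso-bromination at C4 with dearomatisation, then loss of HBr) pools the quinone methide as its HBr adduct. With the current off, 2 is added and its C4 (para to OCH3) attacks the CH2 carbon, a net benzylic C–H/aryl C–H coupling with H2 as by-product.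
4. Step 2: BBr3 removes the methyl helper, which served only to steer the attack to the para carbon.
5. No ring is built. Both benzene rings are bought with their bromines in place, so the 2 + 1 bromine pattern follows from the choice of halves, and no metal that inserts into C–Br bonds is used.
6. Stereochemistry: none to set, because the target has no stereocentre, stereogenic axis or double-bond geometry.

Key step: step 1

Assumption: the SMILES contains no stereogenic element, so the compound is achiral and the request for a single enantiomer is met by the constitution alone.

**Step 1**
Reactants: 1 2,6-dibromo-4-methylphenol; 2 2-bromoanisole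
Product: 6 2,6-dibromo-4-[(3-bromo-4-methoxyphenyl)methyl]phenol, via 4-bromodienone 3 (not isolated), via quinone methide 4 (not isolated), via benzylic bromide 5 (not isolated)
Conditions: (a) graphite (+) | Pt (−), divided cell (Nafion), HBr (33% in AcOH, 1.3 equiv), Bu4NPF6 (0.1 M), CH2Cl2–HFIP 4:1, constant current, 2.0 F mol−1, 25 °C, then current off, 35 °C, 1 h; (b) 2 (3 equiv), HFIP (to CH2Cl2–HFIP 1:4), 40 °C
Reagents that add atoms: none
Why: Proposed new method: the anode oxidises only bromide (to Br2, at a potential below that of 1), and since C2 and C6 of 1 already carry Br the sole nuclear site open to Br+ is C4, ipso to CH3, so 1 is dearomatised to the 4-bromodienone 3, which loses HBr across C4–CH3 to give the p-quinone methide 4, stored by HBr as the benzylic bromide 5 while protons are reduced to H2 at the cathode. With the current off, the HFIP-rich medium ionises 5 back to acid-activated 4, C4 of 2 adds to its exocyclic CH2 (Friedel–Crafts alkylation, a vinylogous 1,6-addition), both rings end aromatic and HBr is returned, so the net change is a benzylic C–H/aryl C–H coupling with loss of H2. The closest known reaction types are halide-mediated indirect electrolysis, the side-chain bromination of 2,6-dihalo-4-methylphenols by way of 4-bromodienones, the "cation pool" order of events in anodic benzylic C–H/aryl C–H coupling and the HFIP-promoted Friedel–Crafts benzylation; their union in one vessel on a brominated cresol is what is new. No ring is closed and no stereocentre is formed. Chemoselectivity rests on the mediator, which avoids the phenoxyl and phenoxenium species that divert 4-alkyl-2,6-dibromophenols into C–O dimerisation, on the charge limit of 2 F mol−1 together with the late addition of 2, so that neither 2 nor ring B of 6 meets positive bromine, and on the absence of any low-valent metal, so that all three C–Br bonds persist. Regioselectivity rests on 2, in which only C4 and C6 are activated by OCH3, the ortho bromine turns the O-methyl group over C6 and no free OH is present for O-alkylation or ortho delivery, so that para attack should prevail, while 1, 5 and ring B of 6 have every ortho and para position filled and cannot self-condense, and the excess of 2 counters a second benzylation.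

**Step 2**
Reactants: 6 2,6-dibromo-4-[(3-bromo-4-methoxyphenyl)methyl]phenol
Product: 7 2-bromo-4-(3,5-dibromo-4-hydroxybenzyl)phenol (target)
Conditions: BBr3 (3 equiv), CH2Cl2, −78 °C to rt; then H2O, 0 °C
Reagents that add atoms: none
Why: Lewis-acid cleavage of an aryl methyl ether with BBr3 (coordination at oxygen, SN2 attack of bromide at CH3) is the standard last step for brominated diarylmethane phenols, the three equivalents allow for the boron that the free ring-B phenol ties up until the aqueous quench, and the C–Br bonds and the diarylmethane CH2 should be inert at or below room temperature.

**Compound list**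
1 | 2,6-dibromo-4-methylphenol | Cc1cc(Br)c(O)c(Br)c1 | starting material
2 | 2-bromoanisole (1-bromo-2-methoxybenzene) | COc1ccccc1Br | starting material
3 | 2,4,6-tribromo-4-methylcyclohexa-2,5-dien-1-one | CC1(Br)C=C(Br)C(=O)C(Br)=C1 | intermediate
4 | 2,6-dibromo-4-methylidenecyclohexa-2,5-dien-1-one | C=C1C=C(Br)C(=O)C(Br)=C1 | intermediate
5 | 2,6-dibromo-4-(bromomethyl)phenol | BrCc1cc(Br)c(O)c(Br)c1 | intermediate
6 | 2,6-dibromo-4-[(3-bromo-4-methoxyphenyl)methyl]phenol | COc1ccc(Cc2cc(Br)c(O)c(Br)c2)cc1Br | intermediate
7 | 2-bromo-4-(3,5-dibromo-4-hydroxybenzyl)phenol | Oc1ccc(Cc2cc(Br)c(O)c(Br)c2)cc1Br | target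

Total step count: 2
Longest linear sequence: 2

**Steps most likely to fail** (the route has only two steps, so both are ranked)

1. Step 1 (labelled step).
   - The oxidation may stall at the dearomatised stage, or acid may shift the bromine from C4 into the ring, so that nuclear instead of side-chain functionalisation results.
   - Left-over positive bromine, or acid-mediated bromine transfer between rings, may halogenate the added arene.
   - In the Friedel–Crafts stage, para selectivity may erode or a second benzylation may occur.
   - The fallback uses known chemistry, sets out from 1 and comes back to the route at 6. Cobalt-catalysed aerobic oxidation of the para-methyl group of 1 (Co(OAc)2, NaOH, O2, MeOH, 60 °C) is a known conversion of 2,6-disubstituted 4-methylphenols and should give 3,5-dibromo-4-hydroxybenzaldehyde F1, which is also commercial. Condensation with tosylhydrazide (MeOH, 60 °C) should give (E)-N'-(3,5-dibromo-4-hydroxybenzylidene)-4-methylbenzenesulfonohydrazide F2. The metal-free reductive coupling of this tosylhydrazone with purchased (3-bromo-4-methoxyphenyl)boronic acid F3 (K2CO3, 1,4-dioxane, 110 °C) forms the same CH2–aryl bond only at the boron-bearing carbon. It needs neither an oxidation nor a transition metal, so the C–Br bonds are left alone, and it delivers 6.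

2. Step 2.
   - Lewis-acid-promoted loss or migration of bromine ortho to the newly freed phenol is possible.
   - Ether cleavage may be incomplete because boron is bound by the ring-B phenol.
   - The fallback changes the helper group, sets out from 1 and comes back to the route at 7. Step 1 is run with purchased 1-bromo-2-(propan-2-yloxy)benzene F4 in place of 2. This should give 2,6-dibromo-4-{[3-bromo-4-(propan-2-yloxy)phenyl]methyl}phenol F5, in which the larger O-alkyl group shields C6 still better. The secondary alkyl aryl ether is then cleaved with BCl3 (CH2Cl2, −20 to 0 °C), a known selective dealkylation that needs a much lighter Lewis-acid load than methyl ether cleavage, to give 7.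

**Further compounds**
F1 | step 1 | 3,5-dibromo-4-hydroxybenzaldehyde | O=Cc1cc(Br)c(O)c(Br)c1
F2 | step 1 | (E)-N'-(3,5-dibromo-4-hydroxybenzylidene)-4-methylbenzenesulfonohydrazide | Cc1ccc(cc1)S(=O)(=O)N/N=C/c1cc(Br)c(O)c(Br)c1
F3 | step 1 | (3-bromo-4-methoxyphenyl)boronic acid (purchased) | COc1ccc(cc1Br)B(O)O
F4 | step 2 | 1-bromo-2-(propan-2-yloxy)benzene (purchased) | CC(C)Oc1ccccc1Br
F5 | step 2 | 2,6-dibromo-4-{[3-bromo-4-(propan-2-yloxy)phenyl]methyl}phenol | CC(C)Oc1ccc(Cc2cc(Br)c(O)c(Br)c2)cc1Br
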